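## Structural features

The target is a germacranolide: a ten-membered carbocycle (C1–C10) fused across C6–C7 to an α-methylene-γ-butyrolactone (ring oxygen on C6, C11=C13, carbonyl C12). The ring holds two trisubstituted alkenes of opposite geometry, Z at C1=C10 (methyl C14) and E at C4=C5 (methyl C15). Four stereocentres stand in a row, C6 (S), C7 (S), C8 (S) and C9 (R). The lactone is cis-fused, and the oxygens on C6, C8 and C9 all lie on the face of the C7–C11 bond. C8 carries the ester of (3R)-3-methyl-4-(octadecanoyloxy)butanoic acid, and C9 a free allylic hydroxyl next to that ester. Fragile points are the α-methylene lactone (Michael acceptor, reducible), the cyclodeca-1,5-diene (Cope rearrangement, transannular cyclisation), the two aliphatic esters, and the C8 ester, which can migrate to the C9 hydroxyl under base. The real difficulty is to make the medium ring with the cis and the trans alkene in the right places and then to set C8 and C9 on a flexible ring. The plan exploits that C9, C10 (with C14), C5, C6, C7 (with C11–C13) and C8 form the carvone skeleton once C5 and C10 are bonded, with C7 already correct, while C1–C4 with C15 is 1-methylcyclobutene. A [2+2] addition across C10=C5 followed by cleavage of C1–C4 and C5–C10 inserts the four carbons and creates both ring alkenes.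

## Logic of the disconnections

29 is opened at the lactone: the O6–C12 bond is cut and C12 is taken back to the carbinol level, giving 26 (through 28 and 27). The α-methylene lactone is the most reactive group and is best made last. The forward step must oxidise a primary allylic alcohol in the presence of two secondary allylic ones.

26 is traced to 25 by putting identical silyl groups on O6 and O12. One fluoride step then frees both. The forward step must not cleave or shift the two esters.

25 is traced to 24 by cutting the C9–H bond (carbinol to ketone). The ketone is what the ring expansion delivers and is needed to functionalise C8. The forward reduction must be 1,2-selective and bring hydride to the face that gives 9R, cis to the C8 ester.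

24 is cut at the C8–O bond into 15 and 23. This is convergent and keeps the lipid chain with its own stereocentre out of the main line. The forward step must be a displacement at C8 with inversion, since 15 is expected to carry its hydroxyl on the face opposite to the C7 arm.

15 is traced to 13 by removing the C8 oxygen. This leaves a ketone with one enolisable α′ position. The forward step demands α′ rather than γ deprotonation and a defined face of attack.

13 is traced to 12 by trading the π bonds C1=C10 and C4=C5 for the σ bonds C1–C4 and C5–C10. A strained medium ring with two trisubstituted alkenes becomes a rigid tricycle. The forward cycloreversion must break C5–C10 rather than C2–C3 and place the cis geometry on C1=C10.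

12 is cut at C10–C1 and C5–C4 into 9 and 11. This is the strategic cut: it returns a six-membered chiral-pool enone and a four-carbon alkene. The forward photocycloaddition needs head-to-tail orientation.

11 is traced to 10 by moving the double bond from the ring to the exocyclic position, because 10 is the purchasable isomer.

9 is traced through 8 and 7 to 6: the O6–Si bond is cut, then the C6–O bond is re-formed with the opposite configuration. Oxygenation of the enone is expected to occur anti to the C7 arm, so the cis relationship needs one inversion.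

6 is traced to 3 by cutting the C6–O bond (through 5 and 4). The forward step demands γ rather than α′ enolisation and oxidation at the γ terminus.

3 is traced through 2 to 1 by cutting O12–Si and then C12–O. The forward allylic oxidation must choose the methyl of the 1,1-disubstituted alkene over the positions of the electron-poor enone.

23 is traced through 22 to 20 and 21 by cutting the stearate O–acyl bond and re-masking the acid as a tert-butyl ester. The free γ-hydroxy acid, which would lactonise, is never formed.

20 is traced through 19 to 16 and 17 by cutting the imide C–N bond and the C2–C3 bond of the butanoate. The auxiliary sets the methyl-bearing stereocentre in the alkylation.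

## Other disconnections considered

Alternative 1: The cut adds a bond between C4 and C9, so the ten-membered ring of the cis-lactone dienone A2 becomes the decalin A1, a tertiary C9 alcohol with a mesylate on C5. Forward, KOC(CH3)3 turns A1 into its alkoxide, which expels the mesylate across the antiperiplanar C4–C9 bond and unveils the C9 ketone and the C4=C5 alkene in one ionic step.
- In favour: the E geometry of C4=C5 follows stereospecifically from the equatorial mesylate, the Z C1=C10 alkene is locked in a six-membered ring beforehand, and the reaction runs far below the temperature of Cope rearrangement.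
- Against: A1 has five stereocentres (C4, C5, C6, C7, C9) to assemble on a decalin. A2 still lacks the C13 methylene and the C8 oxygen, so α-methylenation, C8 oxidation and C9 reduction remain. The strong base also meets an enolisable lactone.
- Comparison: alternative 1 is the better on alkene geometry and on predictability of the ring-forming step. It is the equal on the late C8/C9 problem, which both routes solve on the flexible ring. It is the poorer on step economy, since the chosen plan reaches 13 in two steps from an enone that already holds C11–C13.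

Alternative 2: The ring is cut at C2–C3, giving the open-chain allylic sulfone and allylic bromide A3, whose C8/C9 acetonide would descend from an enzymatic arene cis-dihydrodiol. Forward, KN(SiMe3)2 deprotonates the sulfone at C3 and the carbanion displaces the bromide at C2, closing the ring to A4.
- In favour: all four ring stereocentres, including the cis C8/C9 diol, are fixed in absolute terms before cyclisation, and both alkenes are built with defined geometry in acyclic intermediates.
- Against: a ten-membered ring must be closed by an intramolecular SN2 reaction at high dilution, with SN2′ attack, oligomerisation and loss of the Z geometry of the allylic bromide as competitors. The sulfone must be removed reductively next to two allylic C–O bonds. The freed C8 and C9 hydroxyls must be told apart for acylation, and the linear sequence to A3 is long.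
- Comparison: alternative 2 is clearly the better on control of C8 and C9 and at least the equal on alkene geometry. Its ring closure is mechanistically simple but is the weaker step entropically, and it is the poorer in step count.

Alternative 3: The cut is the C8–C9 bond: the diol A6 is traced to the dialdehyde A5, a C8 aldehyde tethered to a Z-configured C9 enal. Forward, low-valent titanium from TiCl3 and Zn–Cu couple joins the two carbonyl carbons in a pinacol coupling that closes the ring and creates both carbinol centres.
- In favour: the ring, C8 and C9 arise in one step, a titanium-bridged transition state tends to give cis diols in medium rings, and both alkenes are set beforehand.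
- Against: C7 of A5 is α to an aldehyde and β to the C6 ether, so epimerisation and β-elimination threaten. The reagent can deoxygenate the diol to an alkene or reduce the enal. The cis diol can form on either face relative to C7, the two hydroxyls need differentiation, and the lactone with its methylene must still be built from the acetate arm.
- Comparison: alternative 3 is the better in forming the C8/C9 pair convergently and the equal in needing a later selective acylation at C8. The chosen plan is the better in chemoselectivity of the ring-forming step and in steps to the macrocycle, while its control of alkene geometry is the less certain.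

Key step: step 8

Remark: the key-step precursor and product as specified (benzyl-type ether at C6) were checked atom by atom. No error was found: both carry the cis C6–O/C7 relationship of the target and the cis-anti-cis tricycle. The only change is the C6 protecting group, a silyl ether identical to that on O12, which tolerates irradiation and thermolysis and comes off in one step with the other.

Remark: 11 is treated as not purchasable in adequate purity and is made from 10.

Remark: the side-chain acid is built by auxiliary alkylation from 16 and 17 rather than from a chiral-pool hydroxy ester. This takes four steps, about three fewer than homologating the hydroxy ester, and avoids a γ-hydroxy acid.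

TBS = tert-butyldimethylsilyl; TBSO = its ether. Atom labels C1–C15 are germacrane numbers.

## Steps

Step 1
Reactants: 1 (S)-carvone
Product: 2 (5S)-5-(3-hydroxyprop-1-en-2-yl)-2-methylcyclohex-2-en-1-one
Conditions: SeO2 (0.3 equiv), t-BuOOH (2 equiv), salicylic acid (0.1 equiv), CH2Cl2, rt
Reagents that add atoms: tert-butyl hydroperoxide CC(C)(C)OO (oxygen source, relayed through selenium dioxide O=[Se]=O)
Why: Allylic oxidation by SeO2 (ene reaction, then [2,3]-sigmatropic shift) attacks the electron-rich 1,1-disubstituted alkene at its methyl group and leaves the allylic positions of the electron-poor enone alone; the C7 stereocentre is not involved.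

Step 2
Reactants: 2 (5S)-5-(3-hydroxyprop-1-en-2-yl)-2-methylcyclohex-2-en-1-one
Product: 3 (5S)-5-[3-(TBSO)prop-1-en-2-yl]-2-methylcyclohex-2-en-1-one
Conditions: TBSCl, imidazole, CH2Cl2, 0 °C to rt
Reagents that add atoms: tert-butyldimethylsilyl chloride CC(C)(C)[Si](C)(C)Cl
Why: Standard silylation of a primary allylic alcohol; the hydroxyl must be masked before the organomagnesium base of step 3.

Step 3
Reactants: 3 (5S)-5-[3-(TBSO)prop-1-en-2-yl]-2-methylcyclohex-2-en-1-one
Product: 6 (4R,5S)-4-hydroxy-2-methyl-5-[3-(TBSO)prop-1-en-2-yl]cyclohex-2-en-1-one, via bromomagnesium dienolate 4 (not isolated), via trimethylsilyl dienol ether 5 (not isolated)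
Conditions: MeMgBr, FeCl3 (5 mol%), Et2O, −20 °C; Me3SiCl, Et3N, DMPU, −20 to 0 °C; then mCPBA, NaHCO3, CH2Cl2, −20 °C; aq. citric acid
Reagents that add atoms: 3-chloroperoxybenzoic acid OOC(=O)c1cccc(Cl)c1 (the new oxygen of 6); methylmagnesium bromide C[Mg]Br and chlorotrimethylsilane C[Si](C)(C)Cl leave atoms only in 4 and 5
Why: The ferrate base formed from MeMgBr and catalytic FeCl3 removes the γ-proton (C6–H) kinetically, and O-silylation gives the linear dienol ether. The peracid then attacks the γ-terminus anti to the C7 arm (vinylogous Rubottom oxidation), giving the trans γ-hydroxy enone after loss of silicon.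

Step 4
Reactants: 6 (4R,5S)-4-hydroxy-2-methyl-5-[3-(TBSO)prop-1-en-2-yl]cyclohex-2-en-1-one
Product: 7 (1S,6S)-3-methyl-4-oxo-6-[3-(TBSO)prop-1-en-2-yl]cyclohex-2-en-1-yl 4-nitrobenzoate
Conditions: 4-O2NC6H4CO2H, PPh3, DIAD, THF, 0 °C to rt
Reagents that add atoms: 4-nitrobenzoic acid OC(=O)c1ccc(cc1)[N+](=O)[O-]
Why: Mitsunobu esterification: SN2 displacement of the oxyphosphonium group at the allylic carbinol inverts C6 and gives the cis (6S) ester; the acidic nucleophile keeps elimination down.

Step 5
Reactants: 7 (1S,6S)-3-methyl-4-oxo-6-[3-(TBSO)prop-1-en-2-yl]cyclohex-2-en-1-yl 4-nitrobenzoate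
Product: 8 (4S,5S)-4-hydroxy-2-methyl-5-[3-(TBSO)prop-1-en-2-yl]cyclohex-2-en-1-one
Conditions: K2CO3 (0.2 equiv), MeOH, 0 °C
Reagents that add atoms: none
Why: Transesterification of an activated aryl ester at the acyl carbon, so C6 keeps its configuration; the conditions are too mild to drive loss of the γ-oxygen and aromatisation.

Step 6
Reactants: 8 (4S,5S)-4-hydroxy-2-methyl-5-[3-(TBSO)prop-1-en-2-yl]cyclohex-2-en-1-one
Product: 9 (4S,5S)-4-(TBSO)-5-[3-(TBSO)prop-1-en-2-yl]-2-methylcyclohex-2-en-1-one
Conditions: TBSCl, imidazole, DMAP (cat.), DMF, rt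
Reagents that add atoms: tert-butyldimethylsilyl chloride CC(C)(C)[Si](C)(C)Cl
Why: Silylation under buffered conditions avoids the strong base that a benzyl-type ether would need; the silyl ether is transparent above 300 nm, stable to flash thermolysis, and leaves later together with the O12 group.

Step 7
Reactants: 10 methylenecyclobutane
Product: 11 1-methylcyclobutene
Conditions: KOC(CH3)3 (cat.), DMSO, rt; fractional distillation
Reagents that add atoms: none
Why: Base-catalysed prototropic isomerisation through the allyl anion; the equilibrium favours the endocyclic trisubstituted alkene, which is separated by distillation.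

Step 8
Reactants: 9 (4S,5S)-4-(TBSO)-5-[3-(TBSO)prop-1-en-2-yl]-2-methylcyclohex-2-en-1-one; 11 1-methylcyclobutene
Product: 12 (1R,2S,5R,6S,9S,10R)-10-(TBSO)-9-[3-(TBSO)prop-1-en-2-yl]-2,6-dimethyltricyclo[4.4.0.0(2,5)]decan-7-one
Conditions: hν (350–365 nm, Pyrex), 11 (10 equiv), CH2Cl2, −40 °C
Reagents that add atoms: none
Why: Excitation of the enone n,π* band and intersystem crossing give the triplet, which adds the cyclobutene stepwise through a 1,4-biradical; this is the enone–alkene [2+2] photocycloaddition, known for cyclobutenes with cyclohexenones. The one new ring, the cyclobutane C10–C1–C4–C5, is closed by this two-bond cycloaddition (first bond, then radical recombination) and completes the bicyclo[2.2.0]hexane. Head-to-tail orientation (C10–C1 and C5–C4) is required and is supported twice: the donor alkene places its substituted carbon C4 on the β-carbon C5, and the other orientation would join the two fully substituted carbons C10 and C4. C10 and C5 become cis because only the cis-fused bicyclo[4.2.0]octanone closes without strain, and C1 and C4 are cis because they were the ends of the cyclobutene double bond. The alkene approaches the enone face anti to the pseudoaxial C6 silyloxy group and the C7 arm and turns its CH2–CH2 bridge away from the six-membered ring, which gives the cis-anti-cis array. Face selection helps but is not vital, since C1, C4, C5 and C10 all return to sp2 in step 9. A large excess of 11 and low temperature are used so that intermolecular addition outruns crossed addition of the enone to its own 2-propenyl arm.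

Step 9
Reactants: 12 (1R,2S,5R,6S,9S,10R)-10-(TBSO)-9-[3-(TBSO)prop-1-en-2-yl]-2,6-dimethyltricyclo[4.4.0.0(2,5)]decan-7-one
Product: 13 (2Z,6E,8S,9S)-8-(TBSO)-9-[3-(TBSO)prop-1-en-2-yl]-2,6-dimethylcyclodeca-2,6-dien-1-one
Conditions: flash vacuum thermolysis, quartz tube, 480 °C, 0.01 mmHg, contact time ca. 10 ms, trap at −78 °C
Reagents that add atoms: none
Why: Thermal cycloreversion of a bicyclo[2.2.0]hexane: homolysis of the most strained bond C1–C4 gives a cyclohexane-1,4-diyl, and β-scission of C5–C10 turns both radicals into the ring alkenes. The stepwise course gives one cis and one trans alkene; cis is expected at C1=C10, where the developing enone needs a planarity that a trans-cyclodecenone cannot offer, and trans at C4=C5. The short contact time keeps the product from Cope rearrangement.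

Step 10
Reactants: 13 (2Z,6E,8S,9S)-8-(TBSO)-9-[3-(TBSO)prop-1-en-2-yl]-2,6-dimethylcyclodeca-2,6-dien-1-one
Product: 15 (2Z,6E,8S,9R,10R)-8-(TBSO)-9-[3-(TBSO)prop-1-en-2-yl]-10-hydroxy-2,6-dimethylcyclodeca-2,6-dien-1-one, via potassium enolate 14 (not isolated)
Conditions: KN(SiMe3)2, THF, −78 °C; 2-(phenylsulfonyl)-3-phenyloxaziridine, −78 °C; aq. NH4Cl
Reagents that add atoms: 2-(phenylsulfonyl)-3-phenyloxaziridine O=S(=O)(c1ccccc1)N1OC1c1ccccc1 (the hydroxyl oxygen; potassium of 14 comes from KN(SiMe3)2)
Why: Kinetic deprotonation at the α′ carbon C8 and enolate hydroxylation by the N-sulfonyloxaziridine. The oxidant attacks the outer face of the ring enolate with H7 eclipsing the enolate plane, so the hydroxyl should arrive anti to the C7 arm (10R), the epimer that step 15 then inverts.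

Step 11
Reactants: 16 (4S)-4-benzyl-3-propanoyl-1,3-oxazolidin-2-one; 17 tert-butyl bromoacetate
Product: 19 tert-butyl (3R)-4-[(4S)-4-benzyl-2-oxo-1,3-oxazolidin-3-yl]-3-methyl-4-oxobutanoate, via sodium enolate 18 (not isolated)
Conditions: NaN(SiMe3)2, THF, −78 °C; 17, −78 to −40 °C
Reagents that add atoms: none
Why: Evans asymmetric alkylation: the chelated Z-enolate is attacked on the face opposite to the benzyl group, which sets the (R) methyl-bearing centre.

Step 12
Reactants: 19 tert-butyl (3R)-4-[(4S)-4-benzyl-2-oxo-1,3-oxazolidin-3-yl]-3-methyl-4-oxobutanoate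
Product: 20 tert-butyl (3R)-4-hydroxy-3-methylbutanoate
Conditions: LiBH4, H2O (1 equiv), Et2O, 0 °C
Reagents that add atoms: none
Why: Reductive removal of the auxiliary: LiBH4 reduces the activated imide carbonyl to the primary alcohol and leaves the hindered tert-butyl ester; the stereocentre is not enolisable under these conditions.

Step 13
Reactants: 20 tert-butyl (3R)-4-hydroxy-3-methylbutanoate; 21 stearic acid
Product: 22 tert-butyl (3R)-3-methyl-4-(octadecanoyloxy)butanoate
Conditions: DCC, DMAP (cat.), CH2Cl2, 0 °C to rt
Reagents that add atoms: none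
Why: Steglich esterification of a primary alcohol; acylating at once keeps the γ-hydroxy ester from lactonising.

Step 14
Reactants: 22 tert-butyl (3R)-3-methyl-4-(octadecanoyloxy)butanoate
Product: 23 (3R)-3-methyl-4-(octadecanoyloxy)butanoic acid
Conditions: CF3CO2H–CH2Cl2 (1:4), 0 °C to rt
Reagents that add atoms: none
Why: Acidolysis of the tert-butyl ester by loss of isobutene; the primary stearate is inert to these conditions.

Step 15
Reactants: 15 (2Z,6E,8S,9R,10R)-8-(TBSO)-9-[3-(TBSO)prop-1-en-2-yl]-10-hydroxy-2,6-dimethylcyclodeca-2,6-dien-1-one; 23 (3R)-3-methyl-4-(octadecanoyloxy)butanoic acid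
Product: 24 (1S,3Z,7E,9S,10R)-9-(TBSO)-10-[3-(TBSO)prop-1-en-2-yl]-3,7-dimethyl-2-oxocyclodeca-3,7-dien-1-yl (3R)-3-methyl-4-(octadecanoyloxy)butanoate
Conditions: PPh3, DIAD, toluene, 0 °C to rt
Reagents that add atoms: none
Why: Mitsunobu esterification: the carboxylate displaces the oxyphosphonium group at the α-keto carbinol, a position activated for SN2, with inversion. C8 thus becomes S, with the ester on the face of the C7 arm.

Step 16
Reactants: 24 (1S,3Z,7E,9S,10R)-9-(TBSO)-10-[3-(TBSO)prop-1-en-2-yl]-3,7-dimethyl-2-oxocyclodeca-3,7-dien-1-yl (3R)-3-methyl-4-(octadecanoyloxy)butanoate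
Product: 25 (1S,2R,3Z,7E,9S,10R)-9-(TBSO)-10-[3-(TBSO)prop-1-en-2-yl]-2-hydroxy-3,7-dimethylcyclodeca-3,7-dien-1-yl (3R)-3-methyl-4-(octadecanoyloxy)butanoate
Conditions: NaBH4, CeCl3·7H2O, MeOH–THF, −78 °C; AcOH quench
Reagents that add atoms: none
Why: Luche reduction, 1,2-selective for the enone and inert to the esters. Hydride should come from the outer face, anti to the C7–C8 ring bond with H8 eclipsing C10, which places the new hydroxyl cis to the C8 ester (9R); the acidic quench at low temperature prevents acyl migration.

Step 17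
Reactants: 25 (1S,2R,3Z,7E,9S,10R)-9-(TBSO)-10-[3-(TBSO)prop-1-en-2-yl]-2-hydroxy-3,7-dimethylcyclodeca-3,7-dien-1-yl (3R)-3-methyl-4-(octadecanoyloxy)butanoate
Product: 26 (1S,2R,3Z,7E,9S,10S)-2,9-dihydroxy-10-(3-hydroxyprop-1-en-2-yl)-3,7-dimethylcyclodeca-3,7-dien-1-yl (3R)-3-methyl-4-(octadecanoyloxy)butanoate
Conditions: HF·pyridine, pyridine, THF, 0 °C to rt
Reagents that add atoms: none
Why: Fluoride-driven cleavage of both silyl ethers in a buffered, non-basic medium, which spares the two esters and gives no alkoxide that could trigger acyl migration.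

Step 18
Reactants: 26 (1S,2R,3Z,7E,9S,10S)-2,9-dihydroxy-10-(3-hydroxyprop-1-en-2-yl)-3,7-dimethylcyclodeca-3,7-dien-1-yl (3R)-3-methyl-4-(octadecanoyloxy)butanoate
Product: 29 CNP0114940.1, via hydroxy enal 27 (not isolated), via lactol 28 (not isolated)
Conditions: TEMPO (0.2 equiv), PhI(OAc)2 (2.5 equiv), CH2Cl2, rt
Reagents that add atoms: none
Why: Oxoammonium-mediated oxidative lactonisation: the unhindered primary allylic alcohol is oxidised first, the C6 hydroxyl closes the five-membered lactol, and a second oxidation gives the α-methylene lactone. The hindered secondary C9 hydroxyl should react far more slowly; the cis fusion follows from the configurations already set at C6 and C7.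

## Compound list

1 | (S)-carvone, (5S)-2-methyl-5-(prop-1-en-2-yl)cyclohex-2-en-1-one | CC1=CC[C@@H](CC1=O)C(C)=C | starting material
2 | (5S)-5-(3-hydroxyprop-1-en-2-yl)-2-methylcyclohex-2-en-1-one | C=C(CO)[C@@H]1CC(=O)C(C)=CC1 | intermediate
3 | (5S)-5-[3-(tert-butyldimethylsilyloxy)prop-1-en-2-yl]-2-methylcyclohex-2-en-1-one | C=C(CO[Si](C)(C)C(C)(C)C)[C@@H]1CC(=O)C(C)=CC1 | intermediate
4 | bromomagnesium (5R)-2-methyl-5-[3-(TBSO)prop-1-en-2-yl]cyclohexa-1,3-dien-1-olate | C=C(CO[Si](C)(C)C(C)(C)C)[C@@H]1CC(O[Mg]Br)=C(C)C=C1 | intermediate (not isolated)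
5 | trimethyl{[(5R)-2-methyl-5-[3-(TBSO)prop-1-en-2-yl]cyclohexa-1,3-dien-1-yl]oxy}silane | C=C(CO[Si](C)(C)C(C)(C)C)[C@@H]1CC(O[Si](C)(C)C)=C(C)C=C1 | intermediate (not isolated)
6 | (4R,5S)-4-hydroxy-2-methyl-5-[3-(TBSO)prop-1-en-2-yl]cyclohex-2-en-1-one (hydroxyl trans to the arm) | C=C(CO[Si](C)(C)C(C)(C)C)[C@@H]1CC(=O)C(C)=C[C@H]1O | intermediate
7 | (1S,6S)-3-methyl-4-oxo-6-[3-(TBSO)prop-1-en-2-yl]cyclohex-2-en-1-yl 4-nitrobenzoate | C=C(CO[Si](C)(C)C(C)(C)C)[C@@H]1CC(=O)C(C)=C[C@@H]1OC(=O)c2ccc(cc2)[N+](=O)[O-] | intermediate
8 | (4S,5S)-4-hydroxy-2-methyl-5-[3-(TBSO)prop-1-en-2-yl]cyclohex-2-en-1-one (hydroxyl cis to the arm) | C=C(CO[Si](C)(C)C(C)(C)C)[C@@H]1CC(=O)C(C)=C[C@@H]1O | intermediate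
9 | (4S,5S)-4-(TBSO)-5-[3-(TBSO)prop-1-en-2-yl]-2-methylcyclohex-2-en-1-one | C=C(CO[Si](C)(C)C(C)(C)C)[C@@H]1CC(=O)C(C)=C[C@@H]1O[Si](C)(C)C(C)(C)C | intermediate (key-step precursor)
10 | methylenecyclobutane | C=C1CCC1 | starting material
11 | 1-methylcyclobutene | CC1=CCC1 | intermediate
12 | (1R,2S,5R,6S,9S,10R)-10-(TBSO)-9-[3-(TBSO)prop-1-en-2-yl]-2,6-dimethyltricyclo[4.4.0.0(2,5)]decan-7-one (cis-anti-cis) | C=C(CO[Si](C)(C)C(C)(C)C)[C@@H]1CC(=O)[C@@]2(C)[C@@H]3CC[C@]3(C)[C@H]2[C@@H]1O[Si](C)(C)C(C)(C)C | intermediate (key-step product)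
13 | (2Z,6E,8S,9S)-8-(TBSO)-9-[3-(TBSO)prop-1-en-2-yl]-2,6-dimethylcyclodeca-2,6-dien-1-one | C=C(CO[Si](C)(C)C(C)(C)C)[C@@H]1CC(=O)/C(C)=C\CC/C(C)=C/[C@@H]1O[Si](C)(C)C(C)(C)C | intermediate
14 | potassium (2Z,6E,8S,9S)-8-(TBSO)-9-[3-(TBSO)prop-1-en-2-yl]-2,6-dimethylcyclodeca-1(10),2,6-trien-1-olate | C=C(CO[Si](C)(C)C(C)(C)C)[C@@H]1C=C([O-])/C(C)=C\CC/C(C)=C/[C@@H]1O[Si](C)(C)C(C)(C)C.[K+] | intermediate (not isolated)
15 | (2Z,6E,8S,9R,10R)-8-(TBSO)-9-[3-(TBSO)prop-1-en-2-yl]-10-hydroxy-2,6-dimethylcyclodeca-2,6-dien-1-one | C=C(CO[Si](C)(C)C(C)(C)C)[C@@H]1[C@@H](O)C(=O)/C(C)=C\CC/C(C)=C/[C@@H]1O[Si](C)(C)C(C)(C)C | intermediate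
16 | (4S)-4-benzyl-3-propanoyl-1,3-oxazolidin-2-one | CCC(=O)N1[C@@H](Cc2ccccc2)COC1=O | starting material
17 | tert-butyl bromoacetate | CC(C)(C)OC(=O)CBr | starting material
18 | sodium (Z)-1-[(4S)-4-benzyl-2-oxo-1,3-oxazolidin-3-yl]prop-1-en-1-olate | C/C=C(\[O-])N1[C@@H](Cc2ccccc2)COC1=O.[Na+] | intermediate (not isolated)
19 | tert-butyl (3R)-4-[(4S)-4-benzyl-2-oxo-1,3-oxazolidin-3-yl]-3-methyl-4-oxobutanoate | CC(C)(C)OC(=O)C[C@@H](C)C(=O)N1[C@@H](Cc2ccccc2)COC1=O | intermediate
20 | tert-butyl (3R)-4-hydroxy-3-methylbutanoate | CC(C)(C)OC(=O)C[C@@H](C)CO | intermediate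
21 | stearic acid | CCCCCCCCCCCCCCCCCC(=O)O | starting material
22 | tert-butyl (3R)-3-methyl-4-(octadecanoyloxy)butanoate | CC(C)(C)OC(=O)C[C@@H](C)COC(=O)CCCCCCCCCCCCCCCCC | intermediate
23 | (3R)-3-methyl-4-(octadecanoyloxy)butanoic acid | OC(=O)C[C@@H](C)COC(=O)CCCCCCCCCCCCCCCCC | intermediate
24 | (1S,3Z,7E,9S,10R)-9-(TBSO)-10-[3-(TBSO)prop-1-en-2-yl]-3,7-dimethyl-2-oxocyclodeca-3,7-dien-1-yl (3R)-3-methyl-4-(octadecanoyloxy)butanoate | C=C(CO[Si](C)(C)C(C)(C)C)[C@@H]1[C@H](OC(=O)C[C@@H](C)COC(=O)CCCCCCCCCCCCCCCCC)C(=O)/C(C)=C\CC/C(C)=C/[C@@H]1O[Si](C)(C)C(C)(C)C | intermediate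
25 | (1S,2R,3Z,7E,9S,10R)-9-(TBSO)-10-[3-(TBSO)prop-1-en-2-yl]-2-hydroxy-3,7-dimethylcyclodeca-3,7-dien-1-yl (3R)-3-methyl-4-(octadecanoyloxy)butanoate | C=C(CO[Si](C)(C)C(C)(C)C)[C@@H]1[C@H](OC(=O)C[C@@H](C)COC(=O)CCCCCCCCCCCCCCCCC)[C@H](O)/C(C)=C\CC/C(C)=C/[C@@H]1O[Si](C)(C)C(C)(C)C | intermediate
26 | (1S,2R,3Z,7E,9S,10S)-2,9-dihydroxy-10-(3-hydroxyprop-1-en-2-yl)-3,7-dimethylcyclodeca-3,7-dien-1-yl (3R)-3-methyl-4-(octadecanoyloxy)butanoate | C=C(CO)[C@@H]1[C@H](OC(=O)C[C@@H](C)COC(=O)CCCCCCCCCCCCCCCCC)[C@H](O)/C(C)=C\CC/C(C)=C/[C@@H]1O | intermediate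
27 | (1S,2R,3Z,7E,9S,10S)-2,9-dihydroxy-3,7-dimethyl-10-(3-oxoprop-1-en-2-yl)cyclodeca-3,7-dien-1-yl (3R)-3-methyl-4-(octadecanoyloxy)butanoate | C=C(C=O)[C@@H]1[C@H](OC(=O)C[C@@H](C)COC(=O)CCCCCCCCCCCCCCCCC)[C@H](O)/C(C)=C\CC/C(C)=C/[C@@H]1O | intermediate (not isolated)
28 | (3aS,4S,5R,6Z,10E,11aS)-2,5-dihydroxy-6,10-dimethyl-3-methylidene-2,3,3a,4,5,8,9,11a-octahydrocyclodeca[b]furan-4-yl (3R)-3-methyl-4-(octadecanoyloxy)butanoate (both C2 epimers) | C=C1C(O)O[C@H]2/C=C(\C)CC/C=C(/C)[C@@H](O)[C@@H](OC(=O)C[C@@H](C)COC(=O)CCCCCCCCCCCCCCCCC)[C@@H]12 | intermediate (not isolated)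
29 | CNP0114940.1, (3aS,4S,5R,6Z,10E,11aS)-5-hydroxy-6,10-dimethyl-3-methylidene-2-oxo-2,3,3a,4,5,8,9,11a-octahydrocyclodeca[b]furan-4-yl (3R)-3-methyl-4-(octadecanoyloxy)butanoate | C=C1C(=O)O[C@H]2/C=C(\C)CC/C=C(/C)[C@@H](O)[C@@H](OC(=O)C[C@@H](C)COC(=O)CCCCCCCCCCCCCCCCC)[C@@H]12 | target

## Step count and least certain steps

Total step count: 18. Longest linear sequence: 13 steps (1 to 29 through steps 1–6, 8–10 and 15–18). The side chain takes four steps (11–14) and the cyclobutene one (7).

Step 8 (key step). The α-methyl, γ-silyloxy enone may add the external alkene slowly, so that the triplet is diverted into crossed intramolecular addition to its own 2-propenyl arm, and head-to-head orientation may compete. Fallback, from 9 back to 12: the arm is masked. mCPBA epoxidises only the electron-rich 1,1-disubstituted alkene of 9 and gives the side-chain epoxide F1. Irradiation of F1 with 11 as in step 8 gives the epoxy photoadduct F2. Deoxygenation with Zn, NaI and AcOH (iodohydrin, then reductive elimination) restores the alkene and gives 12.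

Step 9. The 1,4-diyl may partition toward cleavage of C2–C3 (a divinylcyclohexanone), the dienone may undergo Cope rearrangement, or the Z-enone may lose conjugation by a thermal 1,5-hydrogen shift on the hot surface. The cis and trans geometries may also fall on the wrong alkenes. Fallback, from 12 to 15: the ketone is converted first (LiN(i-Pr)2, Me3SiCl) into the trimethylsilyl enol ether F3, which has no carbonyl for the hydrogen shift. Thermolysis of F3 under the conditions of step 9 gives the silyloxy triene F4. Rubottom oxidation of F4 with dimethyldioxirane and mild acid work-up then gives 15 directly, so step 10 is skipped.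

Step 3. Deprotonation may occur at the α′ carbon instead of C6, the Grignard reagent may add to the carbonyl, or the peracid may attack C10 of the dienol ether. Fallback, from 3 to 9 without any dienolate (it replaces steps 3–6):
- Luche reduction of 3 gives the cis allylic alcohol F5.
- Acetylation gives the acetate F6.
- Allylic oxidation of the ring methylene with CrO3 and 3,5-dimethylpyrazole gives the enone acetate F7.
- A second Luche reduction, with hydride anti to the C7 arm, gives the cis C6 alcohol F8, so no inversion is needed.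
- Silylation gives the silyl ether acetate F9.
- Methanolysis gives the allylic alcohol F10.
- MnO2 oxidises F10 to 9.

Step 10. The oxidant may attack the other face of the enolate, or deprotonation may occur at the γ carbon C2. Fallback, from 13 to 24: if the hydroxylation delivers the C8 epimer F11 (hydroxyl cis to the arm), F11 is esterified with 23 by DCC and DMAP with retention. This gives 24 without the inversion of step 15.

Step 15. At a hindered carbinol the acid may be activated instead of the alcohol, giving acyl transfer with retention, or elimination toward C7 may take over. Fallback, from 15 to 24: activation and displacement are separated. (CF3SO2)2O and pyridine convert 15 into the α-keto triflate F12. The cesium salt of 23 (Cs2CO3, DMF) displaces the triflate of F12 by SN2 with inversion to give 24.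

Step 16. Hydride may attack the other face of the C9 carbonyl if the C8 acyloxy group rather than the ring bond takes the antiperiplanar position, which would give the 9-epimer, and the intermediate alkoxide may take up the C8 acyl group. Fallback, from 24 to 25: substrate control is replaced by reagent control. Corey–Bakshi–Shibata reduction with the (R)-methyl oxazaborolidine and catecholborane, with the alkenyl side as the large group, should give the 9R alcohol 25 under non-basic conditions. No new compound is formed.

## Further compounds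

F1 | step 8 | (4S,5R)-4-(TBSO)-2-methyl-5-[2-(TBSO-methyl)oxiran-2-yl]cyclohex-2-en-1-one, side-chain epoxide of 9 (both oxirane epimers) | C1OC1(CO[Si](C)(C)C(C)(C)C)[C@@H]2CC(=O)C(C)=C[C@@H]2O[Si](C)(C)C(C)(C)C
F2 | step 8 | side-chain epoxide of photoadduct 12 (both oxirane epimers) | C1OC1(CO[Si](C)(C)C(C)(C)C)[C@@H]2CC(=O)[C@@]3(C)[C@@H]4CC[C@]4(C)[C@H]3[C@@H]2O[Si](C)(C)C(C)(C)C
F3 | step 9 | trimethylsilyl enol ether of 12 (enol ether C8=C9) | C=C(CO[Si](C)(C)C(C)(C)C)[C@@H]1C=C(O[Si](C)(C)C)[C@@]2(C)[C@@H]3CC[C@]3(C)[C@H]2[C@@H]1O[Si](C)(C)C(C)(C)C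
F4 | step 9 | ring-opened silyloxy triene, trimethylsilyl enol ether of 13 (1(10)Z,4E; enol ether C8=C9) | C=C(CO[Si](C)(C)C(C)(C)C)[C@@H]1\C=C(O[Si](C)(C)C)/C(C)=C\CC/C(C)=C/[C@@H]1O[Si](C)(C)C(C)(C)C
F5 | step 3 | (1S,5S)-2-methyl-5-[3-(TBSO)prop-1-en-2-yl]cyclohex-2-en-1-ol | C=C(CO[Si](C)(C)C(C)(C)C)[C@@H]1C[C@H](O)C(C)=CC1
F6 | step 3 | (1S,5S)-2-methyl-5-[3-(TBSO)prop-1-en-2-yl]cyclohex-2-en-1-yl acetate | C=C(CO[Si](C)(C)C(C)(C)C)[C@@H]1C[C@H](OC(C)=O)C(C)=CC1
F7 | step 3 | (1S,5S)-2-methyl-4-oxo-5-[3-(TBSO)prop-1-en-2-yl]cyclohex-2-en-1-yl acetate | C=C(CO[Si](C)(C)C(C)(C)C)[C@@H]1C[C@H](OC(C)=O)C(C)=CC1=O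
F8 | step 3 | (1S,4S,5S)-4-hydroxy-2-methyl-5-[3-(TBSO)prop-1-en-2-yl]cyclohex-2-en-1-yl acetate | C=C(CO[Si](C)(C)C(C)(C)C)[C@@H]1C[C@H](OC(C)=O)C(C)=C[C@@H]1O
F9 | step 3 | (1S,4S,5S)-4-(TBSO)-2-methyl-5-[3-(TBSO)prop-1-en-2-yl]cyclohex-2-en-1-yl acetate | C=C(CO[Si](C)(C)C(C)(C)C)[C@@H]1C[C@H](OC(C)=O)C(C)=C[C@@H]1O[Si](C)(C)C(C)(C)C
F10 | step 3 | (1S,4S,5S)-4-(TBSO)-2-methyl-5-[3-(TBSO)prop-1-en-2-yl]cyclohex-2-en-1-ol | C=C(CO[Si](C)(C)C(C)(C)C)[C@@H]1C[C@H](O)C(C)=C[C@@H]1O[Si](C)(C)C(C)(C)C
F11 | step 10 | (2Z,6E,8S,9R,10S)-8-(TBSO)-9-[3-(TBSO)prop-1-en-2-yl]-10-hydroxy-2,6-dimethylcyclodeca-2,6-dien-1-one (C8 epimer of 15) | C=C(CO[Si](C)(C)C(C)(C)C)[C@@H]1[C@H](O)C(=O)/C(C)=C\CC/C(C)=C/[C@@H]1O[Si](C)(C)C(C)(C)C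
F12 | step 15 | C8 trifluoromethanesulfonate of 15 | C=C(CO[Si](C)(C)C(C)(C)C)[C@@H]1[C@@H](OS(=O)(=O)C(F)(F)F)C(=O)/C(C)=C\CC/C(C)=C/[C@@H]1O[Si](C)(C)C(C)(C)C
F0 | step 16 | none | none
A1 | alternative 1 | decalin lactone with C4–C9 bond, tertiary C9 hydroxyl and equatorial C5 mesylate | O=C1C[C@@H]2C[C@]3(O)C(C)=CCC[C@@]3(C)[C@H](OS(C)(=O)=O)[C@@H]2O1
A2 | alternative 1 | cis-fused lactone (1(10)Z,4E)-cyclodecadien-9-one | O=C1C[C@@H]2CC(=O)/C(C)=C\CC/C(C)=C/[C@@H]2O1
A3 | alternative 2 | open-chain C2 allylic bromide and C3 allylic phenyl sulfone with C8/C9 acetonide | C=C(CO[Si](C)(C)C(C)(C)C)[C@H]([C@@H]1OC(C)(C)O[C@@H]1/C(C)=C\CBr)[C@@H](OCc1ccc(OC)cc1)/C=C(\C)CS(=O)(=O)c1ccccc1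
A4 | alternative 2 | ten-membered ring C3 sulfone (C3 epimer drawn arbitrarily) | C=C(CO[Si](C)(C)C(C)(C)C)[C@@H]1[C@@H]2OC(C)(C)O[C@@H]2/C(C)=C\C[C@@H](S(=O)(=O)c3ccccc3)/C(C)=C/[C@@H]1OCc4ccc(OC)cc4
A5 | alternative 3 | open-chain C8 aldehyde and C9 (Z)-enal | COC(=O)C[C@H](C=O)[C@@H](OCc1ccc(OC)cc1)/C=C(\C)CC/C=C(/C)C=O
A6 | alternative 3 | (1(10)Z,4E)-cyclodecadiene-8,9-cis-diol | COC(=O)C[C@@H]1[C@H](O)[C@H](O)/C(C)=C\CC/C(C)=C/[C@@H]1OCc2ccc(OC)cc2
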